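The earlier runs and the new flask come from a simulation for substances that don't exist, and the scatter is random.

In the spring run L ends far above D, 44.5% against 1.3% of the Q charged at 6.00 d, while D stays low in both runs. The readings look like D being a small stock passed through on the way to L.

in all of them: J 0.0525 M

| run | Q | remark | time |
|---|---|---|---|
| spring | 0.025 M | run made earlier |  |
| noon | 0.038 M | run made earlier |  |
| flask | 0.050 M |  | 10 d |

| run | time / d | L / % | D / % |
|---|---|---|---|
| spring | 0.833 | 10.6 | 2.1 |
| spring | 2.00 | 22.1 | 1.1 |
| spring | 4.00 | 35.7 | 1.4 |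
| spring | 6.00 | 44.5 | 1.3 |
| noon | 0.500 | 4.4 | 0.9 |
| noon | 1.04 | 12.2 | 1.2 |
| noon | 2.50 | 25.1 | 1.7 |
| noon | 6.00 | 41.2 | 1.1 |

(readings scatter by 0.5 percentage points)

1. share of L in L plus D at 5.0 h
2. share of L in L plus D at 10 d



Step one, the feed. This reckoning takes L plus D as the whole product of Q and J. The spring end, read as second order, gives k′, the pseudo-first-order rate constant at the charged J: 0.117 d⁻¹.

Step two, the stock. The holding time τ, the amount of D divided by the feed, is 0.105 d. It is the mean, over the three readings of the first day, of reading time times the share of D in L plus D. With a scatter of 0.5 percentage points, this is a soft reading.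

Step three, the first instants. At 5.0 h, about twice τ, the stock of D is still filling exponentially, so this reckoning gives a share of 56.5% in the flask.

Step four, the middle. Q and J fall together, the feed slows, and D follows it down as τ times the feed while L grows.

Step five, the end. At 10 d the reckoning has 54.5% of Q turned over, and the slowed feed leaves a share of 99.5%.

Step six, the forecast. It gives 52% and 98%, judging that “D may be a short-lived intermediate”. Both values lie below this reckoning.

Step seven, the flask. It gives 62.5% and 99.3%.

    Q + J → E + X (k = 4.90 × 10⁻⁵ M⁻¹ s⁻¹)
    D + X → G (k = 1.22 × 10⁻⁴ M⁻¹ s⁻¹)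
    E → Z (k = 4.11 × 10⁻⁵ s⁻¹)
    E ⇌ L (K = 180, k = 1.03 × 10⁻⁴ s⁻¹)
    E ⇌ D (K = 0.917, k = 1.67 × 10⁻⁴ s⁻¹)

At 5.0 h the flask stands above the reckoned 56.5%, as a holding time shorter than 0.105 d would give. That τ contains no charge, and the neighbour flask with 0.020 M of Q gives 62.4% at 5.0 h. At 10 d, τ and k′ reckon 99.5% for that neighbour, which gives 99.3%. Part of the early share comes from the way back from D to E: with that way removed, the flask at 5.0 h falls from 62.5% to 38.1%. Part of the late share comes from the same way back: with it removed, the flask at 10 d falls from 99.3% to 59.9%.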